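**Retrosynthetic overview**
1. Target 8 ⇒ hydroxylactam 4. Both α-C–Br bonds come from C–O → C–Br exchange with POBr3, and loss of the C5–H aromatises the ring. No pyrrole is brominated by SEAr and no tetrabromopyrrole is N-methylated.
2. Hydroxylactam 4 ⇒ N-methyl-2,3-dibromomaleimide 3 by 1,2-reduction of one imide C=O. This sets the overall oxidation level of the pyrrole, and both β-bromines are already in place.
3. Imide 3 ⇒ 2,3-dibromomaleimide 1 + iodomethane 2.
4. Ring order: the five-membered N-ring is present from the start (as the maleimide); the aromatic pyrrole is formed last, in the deoxybromination step.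

Assumptions: the target is achiral (no stereocentre), so "single enantiomer" is met by the compound itself; the one stereocentre on the route (C5 of 4, 6 and 7) is made racemic and destroyed on aromatisation. Reagents that leave atoms in the product (MeI, POBr3) are numbered like starting materials. Compound 3 is also a catalogue compound, but the route is written from the parent imide 1.

**Step 1**
Reactants: 1 2,3-dibromomaleimide (3,4-dibromo-1H-pyrrole-2,5-dione); 2 iodomethane
Product: 3 2,3-dibromo-N-methylmaleimide (3,4-dibromo-1-methyl-1H-pyrrole-2,5-dione)
Conditions: MeI (1.5 equiv), K2CO3 (1.1 equiv), acetone, rt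
Reagents that add atoms: iodomethane, CI
Why: SN2 N-alkylation of the acidic imide N–H (its potassium salt forms with mild carbonate, which in acetone is too poor a nucleophile to attack the C–Br carbons); no stereocentre is formed.

**Step 2**
Reactants: 3 2,3-dibromo-N-methylmaleimide
Product: 4 (±)-3,4-dibromo-5-hydroxy-1-methyl-1,5-dihydro-2H-pyrrol-2-one
Conditions: NaBH4 (1.0 equiv), CeCl3·7H2O (1.0 equiv), MeOH/THF 1:1, −20 → 0 °C; aq NH4Cl
Reagents that add atoms: none
Why: Luche-type 1,2-reduction of one imide carbonyl, in which Ce(III)/MeOH makes the hydride hard enough to attack C=O and not the bromo-enone carbons, and low temperature stops at the hemiaminal before ring-opening; the imide is symmetric so there is no regiochemistry, and the new C5 stereocentre is formed racemic because step 3 erases it.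

**Step 3**
Reactants: 4 (±)-3,4-dibromo-5-hydroxy-1-methyl-1,5-dihydro-2H-pyrrol-2-one; 5 phosphorus oxybromide
Product: 8 2,3,4,5-tetrabromo-1-methyl-1H-pyrrole, via bromolactam 6 (not isolated), via 2H-pyrrolium salt 7 (not isolated)
Conditions: POBr3 (3.0 equiv), ClCH2CH2Cl, 0 → 80 °C, no base; then ice/aq NaHCO3
Reagents that add atoms: phosphorus oxybromide, O=P(Br)(Br)Br
Why: Proposed new method: POBr3 first converts the hemiaminal OH into a dibromophosphate that ionises to the N-acyliminium ion and is captured by bromide (bromolactam 6), then O-phosphorylates the lactam carbonyl so that bromide addition and dibromophosphate loss give the 2-bromo-2H-pyrrolium salt 7, whose C5–H is lost to aromatise to 8 (base is left out so that C5 is not deprotonated to a pyrrol-2-yl phosphate before bromide has displaced the phosphate); the closest known reactions are the Vilsmeier-type POBr3/POCl3 conversion of 3-pyrrolin-2-ones into 2-halopyrroles and the OH → halide exchange of hydroxylactams and pseudo-acids through N-acyliminium ions; no stereocentre remains because C5 becomes sp2.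

**Compound list**
1 | 2,3-dibromomaleimide (3,4-dibromo-1H-pyrrole-2,5-dione) | O=C1NC(=O)C(Br)=C1Br | starting material
2 | iodomethane | CI | starting material
3 | 2,3-dibromo-N-methylmaleimide (3,4-dibromo-1-methyl-1H-pyrrole-2,5-dione) | CN1C(=O)C(Br)=C(Br)C1=O | intermediate
4 | (±)-3,4-dibromo-5-hydroxy-1-methyl-1,5-dihydro-2H-pyrrol-2-one (racemic) | CN1C(O)C(Br)=C(Br)C1=O | intermediate
5 | phosphorus oxybromide (phosphoryl tribromide) | O=P(Br)(Br)Br | starting material
6 | (±)-3,4,5-tribromo-1-methyl-1,5-dihydro-2H-pyrrol-2-one (racemic, not isolated) | CN1C(Br)C(Br)=C(Br)C1=O | intermediate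
7 | (±)-2,3,4,5-tetrabromo-1-methyl-2H-pyrrol-1-ium dibromophosphate (racemic, not isolated) | C[N+]1=C(Br)C(Br)=C(Br)C1Br.[O-]P(=O)(Br)Br | intermediate
8 | 2,3,4,5-tetrabromo-1-methyl-1H-pyrrole | Cn1c(Br)c(Br)c(Br)c1Br | target

**Total step count:** 3. **Longest linear sequence:** 3 steps (1 → 3 → 4 → 8).

**Steps most likely to fail, with fallbacks**

Step 3 (highest risk). The tandem double deoxybromination is untested on this substrate. The bromolactam 6 has an acidic C5–H and may be trapped as an aromatic pyrrol-2-yl phosphate that bromide cannot displace, or the electron-poor N-acyliminium ion may form too slowly. The fallback sets out from 4 and comes back at 8. Ionic hydrogenation of 4 (Et3SiH, TFA, CH2Cl2, 0 °C → rt) removes the hemiaminal OH through the N-acyliminium ion and gives 3,4-dibromo-1-methyl-1,5-dihydro-2H-pyrrol-2-one F1. This plain 3-pyrrolin-2-one then undergoes the precedented POBr3 aromatising deoxybromination (POBr3, ClCH2CH2Cl, 60 °C, no DMF so that the free α-position is not formylated) to 2,3,4-tribromo-1-methyl-1H-pyrrole F2. The one remaining α-position is brominated with NBS (1.05 equiv, THF, −78 → 0 °C) to give 8. This gives up the bromination-free endgame but needs only one, fully regiodefined, electrophilic bromination.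

Step 2. The hydroxylactam is in equilibrium with its open-chain aldehyde and can be reduced further, and the result is sensitive to temperature and stoichiometry. The fallback sets out from 3 and comes back at 4. Instead of trying to stop at the hemiaminal, 3 is reduced through (excess NaBH4, iPrOH/H2O, 0 °C → rt) to the ring-opened (Z)-2,3-dibromo-4-hydroxy-N-methylbut-2-enamide F3. The allylic alcohol is then re-oxidised (activated MnO2, CH2Cl2, rt, or Dess–Martin periodinane); the resulting Z-aldehyde-amide exists as its cyclic hemiaminal, which is 4. This fallback does not help if hydride attacks the C–Br carbons; the Ce(III) in the main step is there to suppress that.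

Step 1 (lowest risk). Possible problems are incomplete alkylation or attack of base or iodide at the C–Br positions. The fallback sets out from 1 and comes back at 3. Compound 1 is N-acylated with methyl chloroformate and N-methylmorpholine (THF, 0 °C) to methyl 3,4-dibromo-2,5-dioxo-2,5-dihydro-1H-pyrrole-1-carboxylate F4. Methylamine (1.0 equiv, 2 M in THF, CH2Cl2, rt) then opens the activated imide at a ring carbonyl, and the new N-methylamide recloses on the other carbonyl with expulsion of the carbamate nitrogen to give 3 (N-alkoxycarbonylmaleimide transimidation). The N-methyl group then comes from methylamine and no alkylating agent or inorganic base is used.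

**Further compounds**
F1 | step 3 | 3,4-dibromo-1-methyl-1,5-dihydro-2H-pyrrol-2-one | CN1CC(Br)=C(Br)C1=O
F2 | step 3 | 2,3,4-tribromo-1-methyl-1H-pyrrole | Cn1cc(Br)c(Br)c1Br
F3 | step 2 | (Z)-2,3-dibromo-4-hydroxy-N-methylbut-2-enamide | CNC(=O)/C(Br)=C(/Br)CO
F4 | step 1 | methyl 3,4-dibromo-2,5-dioxo-2,5-dihydro-1H-pyrrole-1-carboxylate | COC(=O)N1C(=O)C(Br)=C(Br)C1=O
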